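**Retrosynthetic overview**
- Feature: in the central naphthalene, ring C carries C1 OH, C2 aryl, C3 H and C4 aryl and is fused at C4a/C8a. The only other substituent, C8 OMe on ring D, lies peri to the C1 oxygen. Ring C is therefore read as C3-C6 of a 3-alkoxy-4,6-diaryl-2-pyrone, and ring D as 3-methoxybenzyne.
- Last disconnection: three O-benzyl bonds, cleaved together by hydrogenolysis.
- Key disconnection: C1-C8a and C4-C4a, made by aryne Diels-Alder addition to the pyrone followed by loss of CO2. Ring C is the only ring built; all other rings are bought.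
- Pyrone: both outer units are the same 4-oxy-5-methoxynaphthalen-1-yl group. The C4-aryl and C6-aryl bonds are therefore made in one twofold Suzuki-Miyaura coupling of a 3-(benzyloxy)-4,6-dibromo-2-pyrone with a single boronate.
- Building blocks: the boronate comes from naphthalene-1,8-diol (methylate, para-brominate, benzylate, borylate). The dibromopyrone comes from 3-hydroxy-2-pyrone (dibrominate, benzylate).

Key step: step 8

Assumption: the target is drawn without stereodescriptors, and neither naphthyl-naphthyl axis has the ortho substitution needed to hold a configuration for long, so the axes are treated as equilibrating and no axial control is attempted.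

**Step 1**
Reactants: 1 naphthalene-1,8-diol (1,8-dihydroxynaphthalene)
Product: 2 8-methoxynaphthalen-1-ol
Conditions: MeI (1.05 equiv), K2CO3 (1.1 equiv), acetone, reflux
Reagents that add atoms: iodomethane, CI
Why: Williamson O-methylation; after the first alkylation the remaining OH is held in a peri hydrogen bond to the new OMe and is far less acidic and nucleophilic, so one equivalent of MeI should stop at the monoether.

**Step 2**
Reactants: 2 8-methoxynaphthalen-1-ol
Product: 3 4-bromo-8-methoxynaphthalen-1-ol
Conditions: NBS (1.0 equiv), MeCN, 0 °C, dark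
Reagents that add atoms: N-bromosuccinimide, O=C1CCC(=O)N1Br
Why: Electrophilic aromatic bromination; the free naphthol ring is more activated than the anisole ring, and NBS in polar MeCN favours C4 (para to OH) over C2, which distinguishes the two rings before the phenol is masked.

**Step 3**
Reactants: 3 4-bromo-8-methoxynaphthalen-1-ol
Product: 4 1-(benzyloxy)-4-bromo-8-methoxynaphthalene
Conditions: BnBr, K2CO3, DMF, 60 °C
Reagents that add atoms: benzyl bromide, BrCc1ccccc1
Why: Williamson benzylation; gentle heating in DMF overcomes the peri hydrogen bond, and neither the aryl bromide nor the methyl ether reacts.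

**Step 4**
Reactants: 4 1-(benzyloxy)-4-bromo-8-methoxynaphthalene
Product: 5 2-[4-(benzyloxy)-5-methoxynaphthalen-1-yl]-4,4,5,5-tetramethyl-1,3,2-dioxaborolane
Conditions: B2pin2, PdCl2(dppf) (3 mol %), KOAc, 1,4-dioxane, 90 °C
Reagents that add atoms: bis(pinacolato)diboron, CC1(C)OB(OC1(C)C)B1OC(C)(C)C(C)(C)O1
Why: Miyaura borylation of an aryl bromide; the weak acetate base prevents homocoupling, and both ether types tolerate the conditions.

**Step 5**
Reactants: 6 3-hydroxy-2H-pyran-2-one
Product: 8 4,6-dibromo-3-hydroxy-2H-pyran-2-one, via 4-bromo-3-hydroxy-2H-pyran-2-one 7 (not isolated)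
Conditions: NBS (2.1 equiv), MeCN, 0 °C to rt
Reagents that add atoms: N-bromosuccinimide, O=C1CCC(=O)N1Br
Why: Electrophilic bromination of an enolic hydroxypyrone; the C3 hydroxyl is the strongest donor on the ring and directs first to its ortho carbon C4 and then, through the diene, to its para-like carbon C6, whereas C5 is activated only by the weakly donating acyloxy-type ring oxygen.

**Step 6**
Reactants: 8 4,6-dibromo-3-hydroxy-2H-pyran-2-one
Product: 9 3-(benzyloxy)-4,6-dibromo-2H-pyran-2-one
Conditions: BnBr, K2CO3, acetone, rt
Reagents that add atoms: benzyl bromide, BrCc1ccccc1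
Why: Williamson O-alkylation of an acidic enol; C4 and C6 are blocked by bromine, so the ambident anion is alkylated on oxygen, and a mild base at room temperature spares the two vinylogous acyl bromides.

**Step 7**
Reactants: 9 3-(benzyloxy)-4,6-dibromo-2H-pyran-2-one; 5 2-[4-(benzyloxy)-5-methoxynaphthalen-1-yl]-4,4,5,5-tetramethyl-1,3,2-dioxaborolane (2.3 equiv)
Product: 11 3-(benzyloxy)-4,6-bis[4-(benzyloxy)-5-methoxynaphthalen-1-yl]-2H-pyran-2-one, via monocoupled 4-bromopyrone 10 (not isolated)
Conditions: Pd(OAc)2 (5 mol %), SPhos (10 mol %), K3PO4, toluene/H2O 10:1, 80 °C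
Reagents that add atoms: none
Why: Twofold Suzuki-Miyaura coupling; halogens at C4 and C6 of a 2-pyrone add readily to zerovalent palladium, C6 first and the more hindered C4 second, and because both positions receive the same aryl group no site selectivity is needed, with SPhos serving the ortho-substituted second coupling.

**Step 8**
Reactants: 11 3-(benzyloxy)-4,6-bis[4-(benzyloxy)-5-methoxynaphthalen-1-yl]-2H-pyran-2-one; 12 3-methoxy-2-(trimethylsilyl)phenyl trifluoromethanesulfonate
Product: 15 1-(benzyloxy)-2,4-bis[4-(benzyloxy)-5-methoxynaphthalen-1-yl]-8-methoxynaphthalene, via 3-methoxybenzyne 13 (not isolated), via bridged lactone 14 (not isolated)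
Conditions: 12 (2.5 equiv, in portions), CsF (5 equiv), MeCN/toluene 1:1, 60 °C
Reagents that add atoms: none
Why: Fluoride attacks the silicon of 12 and triflate departs, releasing aryne 13, whose strained in-plane pi bond adds across C3 and C6 of the pyrone in a concerted but asynchronous [4+2] cycloaddition to give bridged lactone 14, and retro-[4+2] loss of CO2, driven by aromatisation, then leaves ring C of 15. The reaction type is the known Diels-Alder/decarboxylation of 2-pyrones with arynes from ortho-silylaryl triflates, although the regiochemistry of this particular pair is a prediction. Ring C is closed by intermolecular annulation, with C1-C8a and C4-C4a formed in the same operation, and pyrone C3, C4, C5 and C6 become C1, C2, C3 and C4, so the oxygen and both outer naphthyl units are placed by the pyrone itself. No stereocentre is left, because the two bridgehead centres of racemic 14 vanish with CO2 and the biaryl axes are not controlled. The step needs one orientation, C3(OBn) bonding to the aryne carbon next to OMe, and three factors favour it: the inductively polarised, distorted aryne forms its leading bond at the carbon remote from OMe, the C3 alkoxy donor makes C6 the nucleophilic diene terminus (ortho rule of 1-alkoxydienes, as seen with 2-alkoxyfurans), and the bulky C6 naphthyl avoids the peri clash with OMe that the opposite orientation would impose. Slow aryne release from sparingly soluble CsF and portionwise 12 keeps the aryne available for the doubly substituted diene rather than for self-condensation.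

**Step 9**
Reactants: 15 1-(benzyloxy)-2,4-bis[4-(benzyloxy)-5-methoxynaphthalen-1-yl]-8-methoxynaphthalene
Product: 16 2,4-bis(4-hydroxy-5-methoxynaphthalen-1-yl)-8-methoxynaphthalen-1-ol (CNP0528831.0)
Conditions: H2 (1 atm), Pd/C (10 wt %), THF/MeOH 1:1, rt, degassed work-up
Reagents that add atoms: none
Why: Catalytic hydrogenolysis of benzyl aryl ethers; methyl ethers, biaryl bonds and naphthalene rings are inert at one atmosphere and room temperature, and the neutral medium spares the oxidation-prone naphthols.

**Compound list**
1 | naphthalene-1,8-diol | Oc1cccc2cccc(O)c12 | starting material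
2 | 8-methoxynaphthalen-1-ol | COc1cccc2cccc(O)c12 | intermediate
3 | 4-bromo-8-methoxynaphthalen-1-ol | COc1cccc2c(Br)ccc(O)c12 | intermediate
4 | 1-(benzyloxy)-4-bromo-8-methoxynaphthalene | COc1cccc2c(Br)ccc(OCc3ccccc3)c12 | intermediate
5 | 2-[4-(benzyloxy)-5-methoxynaphthalen-1-yl]-4,4,5,5-tetramethyl-1,3,2-dioxaborolane | COc1cccc2c(B3OC(C)(C)C(C)(C)O3)ccc(OCc3ccccc3)c12 | intermediate
6 | 3-hydroxy-2H-pyran-2-one | O=c1occcc1O | starting material
7 | 4-bromo-3-hydroxy-2H-pyran-2-one (not isolated) | O=c1occc(Br)c1O | intermediate
8 | 4,6-dibromo-3-hydroxy-2H-pyran-2-one | O=c1oc(Br)cc(Br)c1O | intermediate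
9 | 3-(benzyloxy)-4,6-dibromo-2H-pyran-2-one | O=c1oc(Br)cc(Br)c1OCc1ccccc1 | intermediate
10 | 3-(benzyloxy)-6-[4-(benzyloxy)-5-methoxynaphthalen-1-yl]-4-bromo-2H-pyran-2-one (not isolated) | O=c1oc(-c2ccc(OCc3ccccc3)c3c(OC)cccc23)cc(Br)c1OCc1ccccc1 | intermediate
11 | 3-(benzyloxy)-4,6-bis[4-(benzyloxy)-5-methoxynaphthalen-1-yl]-2H-pyran-2-one | O=c1oc(-c2ccc(OCc3ccccc3)c3c(OC)cccc23)cc(-c2ccc(OCc3ccccc3)c3c(OC)cccc23)c1OCc1ccccc1 | intermediate
12 | 3-methoxy-2-(trimethylsilyl)phenyl trifluoromethanesulfonate | COc1cccc(OS(=O)(=O)C(F)(F)F)c1[Si](C)(C)C | starting material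
13 | 3-methoxybenzyne (1-methoxycyclohexa-1,3-dien-5-yne, not isolated) | COC1=CC=CC#C1 | intermediate
14 | bridged lactone, racemic, not isolated: benzo-fused 2-oxabicyclo[2.2.2]octadien-3-one in which the bridgehead C(OBn) is bonded to the lactone C=O and to the arene carbon ortho to OMe, and the bridgehead C(naphthyl) is bonded to the lactone O | O=C1OC2(c3ccc(OCc4ccccc4)c4c(OC)cccc34)C=C(c3ccc(OCc4ccccc4)c4c(OC)cccc34)C1(OCc1ccccc1)c1c(OC)cccc12 | intermediate
15 | 1-(benzyloxy)-2,4-bis[4-(benzyloxy)-5-methoxynaphthalen-1-yl]-8-methoxynaphthalene | COc1cccc2c(-c3ccc(OCc4ccccc4)c4c(OC)cccc34)cc(-c3ccc(OCc4ccccc4)c4c(OC)cccc34)c(OCc3ccccc3)c12 | intermediate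
16 | 2,4-bis(4-hydroxy-5-methoxynaphthalen-1-yl)-8-methoxynaphthalen-1-ol | COc1cccc2c(-c3cc(-c4ccc(O)c5c(OC)cccc45)c4cccc(OC)c4c3O)ccc(O)c12 | target

Total step count: 9. Longest linear sequence: 7 steps (1, 2, 3, 4, 7, 8, 9).

**Steps most likely to fail**

**Step 8.**
- What may go wrong: regiocontrol may erode. The ring oxygen and the electron-rich C6 naphthyl push electron density towards C3, and the C3 benzyloxy group, squeezed between C2=O and the C4 aryl, may twist out of conjugation and lose its directing power. A diene substituted at both termini may also capture the aryne too slowly, so the aryne is consumed by itself.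
- Fallback: it sets out from 2, uses 5, and returns at 15. Ring C is not built but taken from the naphthol.
  - Compound 2 is brominated ortho and para to the hydroxyl with two equivalents of NBS in MeCN to give 2,4-dibromo-8-methoxynaphthalen-1-ol F1.
  - Benzylation (BnBr, K2CO3, DMF) gives 1-(benzyloxy)-2,4-dibromo-8-methoxynaphthalene F2.
  - A twofold Suzuki-Miyaura coupling of F2 with 5 (Pd(OAc)2, SPhos, K3PO4, toluene/H2O) gives 15.

**Step 5.**
- What may go wrong: the second bromination may go to C5 instead of C6, or bromine may add across the enolic lactone and open the ring.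
- Fallback: it sets out from 4 and returns at 11. Both aryl-carbon bonds are in place before the pyrone ring is closed.
  - Bromine-lithium exchange on 4 (n-BuLi, THF, -78 °C) gives [4-(benzyloxy)-5-methoxynaphthalen-1-yl]lithium F3.
  - F3 is quenched with DMF to give 4-(benzyloxy)-5-methoxynaphthalene-1-carbaldehyde F4.
  - Ethynylmagnesium bromide adds to F4 to give racemic 1-[4-(benzyloxy)-5-methoxynaphthalen-1-yl]prop-2-yn-1-ol F5.
  - Sonogashira coupling of F5 with a second portion of 4 (PdCl2(PPh3)2, CuI, Et3N, 70 °C) gives racemic 1,3-bis[4-(benzyloxy)-5-methoxynaphthalen-1-yl]prop-2-yn-1-ol F6.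
  - MnO2 in CH2Cl2 oxidises F6 to 1,3-bis[4-(benzyloxy)-5-methoxynaphthalen-1-yl]prop-2-yn-1-one F7.
  - The potassium enolate of methyl 2-(benzyloxy)acetate (KHMDS, THF, -78 °C to rt) adds to F7. Carbonyl addition is reversible, so the mixture should drain through conjugate addition to methyl 2-(benzyloxy)-3,5-bis[4-(benzyloxy)-5-methoxynaphthalen-1-yl]-5-oxopent-3-enoate F8.
  - The dienolate of F8 closes on the ester with loss of methoxide to give 11 (Michael addition-lactonisation).

**Step 7.**
- What may go wrong: the aqueous base may open the bromopyrone hydrolytically, the electron-rich boronate may protodeboronate, or the reaction may stall after the first coupling and leave the hindered C4 bromide untouched.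
- Fallback: it sets out from 4, uses 9, and returns at 11. The base-dependent boron chemistry is replaced by a base-free organozinc coupling.
  - The aryllithium F3, made from 4 as above, is transmetalated with ZnCl2 in THF to chlorido[4-(benzyloxy)-5-methoxynaphthalen-1-yl]zinc F9.
  - F9 (2.5 equiv) undergoes a twofold Negishi coupling with 9 (Pd2(dba)3, SPhos, THF, 50 °C) to give 11.

**Further compounds**
F1 | step 8 | 2,4-dibromo-8-methoxynaphthalen-1-ol | COc1cccc2c(Br)cc(Br)c(O)c12
F2 | step 8 | 1-(benzyloxy)-2,4-dibromo-8-methoxynaphthalene | COc1cccc2c(Br)cc(Br)c(OCc3ccccc3)c12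
F3 | step 5 | [4-(benzyloxy)-5-methoxynaphthalen-1-yl]lithium | [Li]c1ccc(OCc2ccccc2)c2c(OC)cccc12
F4 | step 5 | 4-(benzyloxy)-5-methoxynaphthalene-1-carbaldehyde | COc1cccc2c(C=O)ccc(OCc3ccccc3)c12
F5 | step 5 | 1-[4-(benzyloxy)-5-methoxynaphthalen-1-yl]prop-2-yn-1-ol (racemic) | COc1cccc2c(C(O)C#C)ccc(OCc3ccccc3)c12
F6 | step 5 | 1,3-bis[4-(benzyloxy)-5-methoxynaphthalen-1-yl]prop-2-yn-1-ol (racemic) | COc1cccc2c(C(O)C#Cc3ccc(OCc4ccccc4)c4c(OC)cccc34)ccc(OCc3ccccc3)c12
F7 | step 5 | 1,3-bis[4-(benzyloxy)-5-methoxynaphthalen-1-yl]prop-2-yn-1-one | COc1cccc2c(C(=O)C#Cc3ccc(OCc4ccccc4)c4c(OC)cccc34)ccc(OCc3ccccc3)c12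
F8 | step 5 | methyl 2-(benzyloxy)-3,5-bis[4-(benzyloxy)-5-methoxynaphthalen-1-yl]-5-oxopent-3-enoate (alkene geometry equilibrating through the dienolate, not isolated) | COC(=O)C(OCc1ccccc1)C(=CC(=O)c1ccc(OCc2ccccc2)c2c(OC)cccc12)c1ccc(OCc2ccccc2)c2c(OC)cccc12
F9 | step 7 | chlorido[4-(benzyloxy)-5-methoxynaphthalen-1-yl]zinc | Cl[Zn]c1ccc(OCc2ccccc2)c2c(OC)cccc12
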